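**Retrosynthetic overview**
1. Target 17 ⇐ 15 + 3,4-dimethylpent-3-enoic acid 16, by selective esterification of the side-chain OH.
2. 15 ⇐ quinone 14 (two phenols as MOM ethers, carbinol as TES ether); one acid treatment unmasks all three oxygens.
3. Key disconnection: the quinone ring of 14 by Dötz benzannulation (alkyne insertion, CO insertion, 6π-electrocyclisation) of aryl Fischer carbene 12 with chiral alkyne 6, then oxidative work-up.
4. 6 ⇐ methyl (R)-glycidate 1, which carries the only stereocentre, via cuprate opening, silylation and ester-to-alkyne homologation; 12 ⇐ hydroquinone 7.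
5. Ring order: the benzenoid ring is bought as hydroquinone; the quinone ring is the only ring made, in step 6.

Assumption: 3,4-dimethylpent-3-enoic acid (16), methyl (R)-glycidate (1) and the Grignard solution 2 are taken as catalogue items.

**Route**

Step 1
Reactants: 1 methyl (2R)-oxirane-2-carboxylate; 2 (2-methylprop-1-en-1-yl)magnesium bromide
Product: 3 methyl (2R)-2-hydroxy-5-methylhex-4-enoate
Conditions: CuBr·SMe2 (10 mol%), THF, −78 → −40 °C; aq NH4Cl
Reagents that add atoms: none
Why: Copper-catalysed Grignard opening of the epoxide (SN2 at the unhindered CH2, faster than ester addition at low temperature) installs the prenyl chain without touching C2, so the bought (R) centre is carried over unchanged.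

Step 2
Reactants: 3 methyl (2R)-2-hydroxy-5-methylhex-4-enoate
Product: 4 methyl (2R)-5-methyl-2-(triethylsilyloxy)hex-4-enoate
Conditions: TESCl, imidazole, DMF, 0 °C → rt
Reagents that add atoms: chlorotriethylsilane, CC[Si](Cl)(CC)CC
Why: Standard silyl ether formation masks the hydroxyl for the hydride and carbene steps and is later removed in the same acid step as the MOM groups; the stereocentre is not involved.

Step 3
Reactants: 4 methyl (2R)-5-methyl-2-(triethylsilyloxy)hex-4-enoate
Product: 6 triethyl{[(3R)-6-methylhept-5-en-1-yn-3-yl]oxy}silane, via silyloxy aldehyde 5 (not isolated)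
Conditions: DIBAL-H (1.1 eq), CH2Cl2, −78 °C; then MeOH, dimethyl (1-diazo-2-oxopropyl)phosphonate, K2CO3, −78 °C → rt
Reagents that add atoms: dimethyl (1-diazo-2-oxopropyl)phosphonate, COP(=O)(OC)C(=[N+]=[N-])C(C)=O
Why: DIBAL-H half-reduction stops at the aluminium hemiacetal at −78 °C, and the aldehyde released by MeOH is trapped at once in a Seyferth–Gilbert homologation with the Ohira–Bestmann reagent, under which α-silyloxy aldehydes normally keep their configuration.

Step 4
Reactants: 7 hydroquinone
Product: 8 1,4-bis(methoxymethoxy)benzene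
Conditions: NaH, MOMCl, DMF, 0 °C → rt
Reagents that add atoms: chloromethyl methyl ether, COCCl
Why: Williamson-type O-alkylation of the bis-phenoxide gives MOM ethers that direct ortho-lithiation, survive the carbene chemistry and come off with dilute acid.

Step 5
Reactants: 8 1,4-bis(methoxymethoxy)benzene; 9 hexacarbonylchromium
Product: 12 pentacarbonyl{[2,5-bis(methoxymethoxy)phenyl](methoxy)methylidene}chromium(0), via aryllithium 10 (not isolated), via lithium acylchromate 11 (not isolated)
Conditions: n-BuLi, THF, 0 °C → rt; Cr(CO)6, THF/Et2O, 0 °C → rt; Me3OBF4, CH2Cl2, 0 °C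
Reagents that add atoms: trimethyloxonium tetrafluoroborate, C[O+](C)C.F[B-](F)(F)F
Why: MOM-directed ortho-lithiation, addition of the aryllithium to a CO ligand and O-methylation of the acylchromate is the classical Fischer carbene synthesis.

Step 6
Reactants: 12 pentacarbonyl{[2,5-bis(methoxymethoxy)phenyl](methoxy)methylidene}chromium(0); 6 triethyl{[(3R)-6-methylhept-5-en-1-yn-3-yl]oxy}silane
Product: 14 5,8-bis(methoxymethoxy)-2-[(1R)-4-methyl-1-(triethylsilyloxy)pent-3-en-1-yl]naphthalene-1,4-dione, via chromium-bound naphthol 13 (not isolated)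
Conditions: THF, 50 °C, Ar, 16 h; then CAN, MeCN/H2O, 0 °C
Reagents that add atoms: water, O
Why: Dötz benzannulation builds the new ring by alkyne insertion, CO insertion to a chromium-bound dienylketene and 6π-electrocyclisation onto the free ortho position, and CAN then strips chromium and oxidises the 4-methoxy-1-naphthol ring to the quinone while the propargylic stereocentre is a spectator.

Step 7
Reactants: 14 5,8-bis(methoxymethoxy)-2-[(1R)-4-methyl-1-(triethylsilyloxy)pent-3-en-1-yl]naphthalene-1,4-dione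
Product: 15 5,8-dihydroxy-2-[(1R)-1-hydroxy-4-methylpent-3-en-1-yl]naphthalene-1,4-dione
Conditions: 3 M aq HCl/THF (1:3), rt → 40 °C
Reagents that add atoms: none
Why: Acid hydrolysis of the silyl ether and of the two peri-MOM acetals unmasks 15 without breaking the C–O bond at the stereocentre.

Step 8
Reactants: 15 5,8-dihydroxy-2-[(1R)-1-hydroxy-4-methylpent-3-en-1-yl]naphthalene-1,4-dione; 16 3,4-dimethylpent-3-enoic acid
Product: 17 (1R)-1-(5,8-dihydroxy-1,4-dioxo-1,4-dihydronaphthalen-2-yl)-4-methylpent-3-en-1-yl 3,4-dimethylpent-3-enoate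
Conditions: DCC, DMAP (cat.), CH2Cl2, 0 °C → rt
Reagents that add atoms: none
Why: Steglich esterification acylates only the side-chain hydroxyl because both phenols are locked in hydrogen bonds to the quinone carbonyls, and acylation on oxygen retains the (R) configuration.

**Compound list**
1 | methyl (2R)-oxirane-2-carboxylate (methyl (R)-glycidate) | COC(=O)[C@H]1CO1 | starting material
2 | (2-methylprop-1-en-1-yl)magnesium bromide | CC(C)=C[Mg]Br | starting material
3 | methyl (2R)-2-hydroxy-5-methylhex-4-enoate | COC(=O)[C@H](O)CC=C(C)C | intermediate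
4 | methyl (2R)-5-methyl-2-(triethylsilyloxy)hex-4-enoate | COC(=O)[C@H](O[Si](CC)(CC)CC)CC=C(C)C | intermediate
5 | (2R)-5-methyl-2-(triethylsilyloxy)hex-4-enal | O=C[C@H](O[Si](CC)(CC)CC)CC=C(C)C | intermediate (not isolated)
6 | triethyl{[(3R)-6-methylhept-5-en-1-yn-3-yl]oxy}silane | C#C[C@H](O[Si](CC)(CC)CC)CC=C(C)C | intermediate
7 | hydroquinone | Oc1ccc(O)cc1 | starting material
8 | 1,4-bis(methoxymethoxy)benzene | COCOc1ccc(OCOC)cc1 | intermediate
9 | hexacarbonylchromium | O=C=[Cr](=C=O)(=C=O)(=C=O)(=C=O)=C=O | starting material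
10 | [2,5-bis(methoxymethoxy)phenyl]lithium | [Li]c1cc(OCOC)ccc1OCOC | intermediate (not isolated)
11 | lithium pentacarbonyl{[2,5-bis(methoxymethoxy)phenyl](oxido)methylidene}chromate | [Li+].[O-]C(=[Cr](=C=O)(=C=O)(=C=O)(=C=O)=C=O)c1cc(OCOC)ccc1OCOC | intermediate (not isolated)
12 | pentacarbonyl{[2,5-bis(methoxymethoxy)phenyl](methoxy)methylidene}chromium(0) | COCOc1ccc(OCOC)c(c1)C(OC)=[Cr](=C=O)(=C=O)(=C=O)(=C=O)=C=O | intermediate
13 | 4-methoxy-5,8-bis(methoxymethoxy)-2-[(1R)-4-methyl-1-(triethylsilyloxy)pent-3-en-1-yl]naphthalen-1-ol (formed as its Cr(CO)3 complex) | CC(C)=CC[C@@H](O[Si](CC)(CC)CC)c1cc(OC)c2c(OCOC)ccc(OCOC)c2c1O | intermediate (not isolated)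
14 | 5,8-bis(methoxymethoxy)-2-[(1R)-4-methyl-1-(triethylsilyloxy)pent-3-en-1-yl]naphthalene-1,4-dione | CC(C)=CC[C@@H](O[Si](CC)(CC)CC)C1=CC(=O)c2c(OCOC)ccc(OCOC)c2C1=O | intermediate
15 | 5,8-dihydroxy-2-[(1R)-1-hydroxy-4-methylpent-3-en-1-yl]naphthalene-1,4-dione | CC(C)=CC[C@@H](O)C1=CC(=O)c2c(O)ccc(O)c2C1=O | intermediate
16 | 3,4-dimethylpent-3-enoic acid | CC(C)=C(C)CC(O)=O | starting material
17 | (1R)-1-(5,8-dihydroxy-1,4-dioxo-1,4-dihydronaphthalen-2-yl)-4-methylpent-3-en-1-yl 3,4-dimethylpent-3-enoate | CC(C)=CC[C@@H](OC(=O)CC(C)=C(C)C)C1=CC(=O)c2c(O)ccc(O)c2C1=O | target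

**Step count and risks**
Total: 8 steps. Longest linear sequence: 6 steps (1 → 3 → 4 → 6 → 14 → 15 → 17); the carbene branch (7 → 8 → 12) is 2 steps.

Step 6 (most likely to fail). Ortho-alkoxy aryl carbenes can divert to indenes or cyclobutenones, and the MOM ethers must survive the CAN work-up. The fallback sets out from 6 and comes back at 15. It makes the carbinol-bearing ring as a benzoquinone by benzannulation with an alkenyl carbene and adds the second ring by a Diels–Alder reaction, so no phenol protection is needed. (E)-(2-Bromoethenyl)trimethylsilane is lithiated with t-BuLi, added to 9 and O-methylated to give pentacarbonyl{methoxy[(E)-2-(trimethylsilyl)ethenyl]methylidene}chromium(0) F1, a stable stand-in for the parent vinyl carbene. Benzannulation of F1 with 6 (the silyl group ends on the phenol oxygen and is lost on oxidation) and CAN work-up give 2-[(1R)-4-methyl-1-(triethylsilyloxy)pent-3-en-1-yl]cyclohexa-2,5-diene-1,4-dione F2. Succinic anhydride with TMSOTf/Et3N gives 2,5-bis(trimethylsilyloxy)furan F3. [4+2] cycloaddition of F3 to the unsubstituted C=C of F2 in CH2Cl2, followed by ring opening and enolisation, gives triethylsilyl ether F4. Dilute aq HCl/THF then returns 15.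

Step 7. The free carbinol of 15 may cyclise onto the prenyl alkene or solvolyse under acid before both MOM groups are gone. The fallback sets out from 14 and comes back at 17, bypassing 15, by changing the order so that the carbinol is acylated before the phenols are unmasked. HF·pyridine in THF at 0 °C removes only the TES group to give 2-[(1R)-1-hydroxy-4-methylpent-3-en-1-yl]-5,8-bis(methoxymethoxy)naphthalene-1,4-dione F5. Steglich esterification with 16 gives (1R)-1-[5,8-bis(methoxymethoxy)-1,4-dioxo-1,4-dihydronaphthalen-2-yl]-4-methylpent-3-en-1-yl 3,4-dimethylpent-3-enoate F6. TFA/CH2Cl2 at 0 °C with aqueous work-up then cleaves the MOM ethers to give 17.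

Step 3. The α-silyloxy aldehyde may partly epimerise under K2CO3/MeOH, or the one-pot may stall on aluminium salts. The fallback sets out from 4 and comes back at 6, replacing the diazophosphonate homologation by a Corey–Fuchs sequence. After DIBAL-H reduction, aldehyde 5 is isolated cold and treated with CBr4/PPh3/Et3N in CH2Cl2 at 0 °C to give triethyl{[(3R)-1,1-dibromo-6-methylhepta-1,5-dien-3-yl]oxy}silane F7. n-BuLi (2.1 eq) in THF at −78 °C then gives 6 by Fritsch–Buttenberg–Wiechell rearrangement.

**Further compounds**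
F1 | step 6 | pentacarbonyl{methoxy[(E)-2-(trimethylsilyl)ethenyl]methylidene}chromium(0) | COC(/C=C/[Si](C)(C)C)=[Cr](=C=O)(=C=O)(=C=O)(=C=O)=C=O
F2 | step 6 | 2-[(1R)-4-methyl-1-(triethylsilyloxy)pent-3-en-1-yl]cyclohexa-2,5-diene-1,4-dione | CC(C)=CC[C@@H](O[Si](CC)(CC)CC)C1=CC(=O)C=CC1=O
F3 | step 6 | 2,5-bis(trimethylsilyloxy)furan | C[Si](C)(C)Oc1ccc(O[Si](C)(C)C)o1
F4 | step 6 | 5,8-dihydroxy-2-[(1R)-4-methyl-1-(triethylsilyloxy)pent-3-en-1-yl]naphthalene-1,4-dione | CC(C)=CC[C@@H](O[Si](CC)(CC)CC)C1=CC(=O)c2c(O)ccc(O)c2C1=O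
F5 | step 7 | 2-[(1R)-1-hydroxy-4-methylpent-3-en-1-yl]-5,8-bis(methoxymethoxy)naphthalene-1,4-dione | CC(C)=CC[C@@H](O)C1=CC(=O)c2c(OCOC)ccc(OCOC)c2C1=O
F6 | step 7 | (1R)-1-[5,8-bis(methoxymethoxy)-1,4-dioxo-1,4-dihydronaphthalen-2-yl]-4-methylpent-3-en-1-yl 3,4-dimethylpent-3-enoate | CC(C)=CC[C@@H](OC(=O)CC(C)=C(C)C)C1=CC(=O)c2c(OCOC)ccc(OCOC)c2C1=O
F7 | step 3 | triethyl{[(3R)-1,1-dibromo-6-methylhepta-1,5-dien-3-yl]oxy}silane | BrC(Br)=C[C@H](O[Si](CC)(CC)CC)CC=C(C)C
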